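**Strategy.** The 3,4-dihydro-2H-pyran (O1', spiro C2', C3', C4', C5', C6') is not closed as a six-membered ring. It is reached by two-atom ring expansion of a spiro-cyclobutane (C2', C3', C4', C5') whose C5' carries the formyl group that becomes C6'–O1'. Heating breaks the strained bond between the two quaternary, carbonyl-flanked carbons C2' and C5' and re-forms C2'–O1' on the open face of the lactone, which sets the spiro centre. The cyclobutane is the head-to-head [2+2] photoadduct of (+)-alantolactone and the ent-elemane enal; the enal comes from a catalytic asymmetric Diels–Alder reaction.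

Key step: step 9

Assumption: the elemane half of the target is antipodal to commercial (−)-β-elemene and is therefore made de novo; the facial sense of the oxazaborolidinium catalyst in step 3 is taken from the formyl C–H···O binding model, and the antipodal catalyst would be used if the opposite sense were observed.

Step 1
Reactants: 1 methylglyoxal (2-oxopropanal, aqueous solution); 2 2-(triphenylphosphoranylidene)propanal
Product: 3 (2E)-2-methyl-4-oxopent-2-enal
Conditions: CH2Cl2/H2O, 0 °C → rt, excess of 1
Reagents that add atoms: none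
Why: Wittig olefination of the aldehyde group of 1 (the ketone is much less electrophilic) by the formyl-stabilised ylide should give the E-trisubstituted alkene with acetyl trans to CHO.

Step 2
Reactants: 4 methyl vinyl ketone
Product: 5 2-(triisopropylsilyloxy)buta-1,3-diene
Conditions: TIPSOTf, Et3N, Et2O, 0 °C
Reagents that add atoms: triisopropylsilyl trifluoromethanesulfonate CC(C)[Si](C(C)C)(C(C)C)OS(=O)(=O)C(F)(F)F
Why: Soft enolisation of the methyl ketone and O-silylation is the standard entry to 2-silyloxydienes; the bulky silyl group should make the diene stable to the acidic catalyst of step 3.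

Step 3
Reactants: 3 (2E)-2-methyl-4-oxopent-2-enal; 5 2-(triisopropylsilyloxy)buta-1,3-diene
Product: 6 (1S,6S)-6-acetyl-1-methyl-4-[(triisopropylsilyl)oxy]cyclohex-3-ene-1-carbaldehyde
Conditions: (R)-o-tolyl oxazaborolidinium triflimide [from (R)-α,α-diphenylprolinol, tri(o-tolyl)boroxine, Tf2NH] (20 mol %), CH2Cl2, −78 → −40 °C
Reagents that add atoms: none
Why: Catalytic asymmetric Diels–Alder reaction in which the catalyst binds the formyl group, the nucleophilic C1 of 5 bonds to C3 of 3 (β to CHO, "para" orientation), suprafacial addition turns the E geometry into the trans CHO/acetyl relationship, and shielding of one enal face by the catalyst aryl group should set both stereocentres as (1S,6S).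

Step 4
Reactants: 6 (1S,6S)-6-acetyl-1-methyl-4-[(triisopropylsilyl)oxy]cyclohex-3-ene-1-carbaldehyde
Product: 8 (3R,4R)-4-ethenyl-4-methyl-3-(prop-1-en-2-yl)cyclohexan-1-one (ent-geijerone), via silyl enol ether 7 (not isolated)
Conditions: Cp2TiMe2 (3 equiv), toluene, 70 °C, dark; then TBAF, AcOH, THF, 0 °C
Reagents that add atoms: dimethyltitanocene C[Ti](C)(C1C=CC=C1)C1C=CC=C1
Why: Non-basic carbonyl methylenation by the titanium methylidene should turn CHO into vinyl and acetyl into isopropenyl without epimerising the acetyl-bearing carbon or triggering aldol closure of the 1,4-dicarbonyl unit, and fluoride then unmasks the ring ketone; no stereocentre is formed.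

Step 5
Reactants: 8 (3R,4R)-4-ethenyl-4-methyl-3-(prop-1-en-2-yl)cyclohexan-1-one
Product: 10 1-[(1S,3R,4R)-4-ethenyl-4-methyl-3-(prop-1-en-2-yl)cyclohexyl]ethan-1-one, via methyl enol ether 9 (not isolated)
Conditions: Ph3P(+)CH(OMe)CH3 Cl(−), KOtBu, THF, −20 °C → rt; then 1 M HCl, THF, rt; then K2CO3, MeOH, rt
Reagents that add atoms: (1-methoxyethyl)triphenylphosphonium chloride COC(C)[P+](c1ccccc1)(c1ccccc1)c1ccccc1.[Cl-]; water O
Why: Wittig reaction with the α-methoxy ylide and hydrolysis of the enol ether is a one-carbon-plus-methyl homologation to the acetyl group, and base equilibration of the epimerisable centre should place acetyl equatorial, cis to the equatorial isopropenyl group (1S).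

Step 6
Reactants: 10 1-[(1S,3R,4R)-4-ethenyl-4-methyl-3-(prop-1-en-2-yl)cyclohexyl]ethan-1-one
Product: 11 N'-{(1E)-1-[(1S,3R,4R)-4-ethenyl-4-methyl-3-(prop-1-en-2-yl)cyclohexyl]ethylidene}-2,4,6-tri(propan-2-yl)benzenesulfonohydrazide
Conditions: 2,4,6-triisopropylbenzenesulfonohydrazide, THF, cat. HCl, rt
Reagents that add atoms: 2,4,6-triisopropylbenzenesulfonohydrazide CC(C)c1cc(C(C)C)c(S(=O)(=O)NN)c(C(C)C)c1
Why: Condensation of the methyl ketone with the hindered arenesulfonyl hydrazide should give the E-hydrazone (sulfonamide syn to the methyl group), the substrate for the Shapiro reaction; the adjacent centre stays in its thermodynamic equatorial configuration.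

Step 7
Reactants: 11 N'-{(1E)-1-[(1S,3R,4R)-4-ethenyl-4-methyl-3-(prop-1-en-2-yl)cyclohexyl]ethylidene}-2,4,6-tri(propan-2-yl)benzenesulfonohydrazide
Product: 13 2-[(1S,3R,4R)-4-ethenyl-4-methyl-3-(prop-1-en-2-yl)cyclohexyl]prop-2-enal (ent-elemenal), via vinyllithium 12 (not isolated)
Conditions: n-BuLi (2.2 equiv), TMEDA, hexane/THF, −78 → 0 °C; then DMF, −78 °C → rt; H2O
Reagents that add atoms: N,N-dimethylformamide CN(C)C=O; n-butyllithium CCCC[Li] (lithium of 12 only)
Why: Shapiro reaction, in which the dianion forms at the less hindered methyl group, loses sulfinate and N2 to the 1-substituted vinyllithium, and formylation with DMF should give the 2-substituted acrolein without touching the ring stereocentres.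

Step 8
Reactants: 13 2-[(1S,3R,4R)-4-ethenyl-4-methyl-3-(prop-1-en-2-yl)cyclohexyl]prop-2-enal; 14 (+)-alantolactone
Product: 15 (1S,2S,3a'R,5'S,8a'R,9a'R)-2-[(1S,3R,4R)-4-ethenyl-4-methyl-3-(prop-1-en-2-yl)cyclohexyl]-5',8a'-dimethyl-2'-oxo-3a',5',6',7',8',8a',9',9a'-octahydro-2'H-spiro[cyclobutane-1,3'-naphtho[2,3-b]furan]-2-carbaldehyde
Conditions: 14 (5 equiv, excess recovered), 9H-xanthen-9-one (20 mol %), hν (365 nm), MeCN, −20 °C
Reagents that add atoms: none
Why: Crossed [2+2] photocycloaddition of the enone–alkene type through the enal triplet, whose β-CH2 should bond to the exocyclic CH2 of 14 to give the 1,4-diradical with two tertiary carbonyl-stabilised centres (hence head-to-head), the s-trans oxallyl end cannot close on oxygen, and C–C closure on the exo face of the lactone should set the spiro carbon (S) with the cyclohexyl group anti to the decalin-bearing lactone carbon; the epimer at the formyl-bearing carbon serves equally in step 9.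

Step 9
Reactants: 15 spiro-cyclobutane carbaldehyde
Product: 16 (3R,3aS,5S,8aR,9aR)-5'-[(1S,3R,4R)-4-ethenyl-4-methyl-3-(prop-1-en-2-yl)cyclohexyl]-5,8a-dimethyl-3',3a,4',5,6,7,8,8a,9,9a-decahydro-2H-spiro[naphtho[2,3-b]furan-3,2'-pyran]-2-one (CNP0175206.1)
Conditions: toluene (0.02 M), BHT (10 mol %), 130 °C, sealed tube, argon, dark
Reagents that add atoms: none
Why: Proposed new method: on heating, the bond between the spiro carbon C2' (α to the lactone carbonyl) and the formyl-bearing C5' should break homolytically or in a strongly asynchronous concerted way, because both carbons are quaternary, both radicals are tertiary and carbonyl-stabilised and cyclobutane strain is released; the oxallyl oxygen then recombines with C2', a 1,3-shift of C2' from carbon to oxygen that expands the cyclobutane by C6' and O1' into the 3,4-dihydro-2H-pyran. The closest known reaction types are the thermal vinylcyclobutane-to-cyclohexene rearrangement, the isomerisation of donor-substituted acylcyclobutanes to dihydropyrans and the Cloke–Wilson rearrangement of acylcyclopropanes; no donor is present here, so the diradical manifold is used. The six-membered ring closes by C–O bond formation in a 6-endo recombination that places the new C5'=C6' enol ether bond inside the ring; carbon recombination only regenerates 15 or its epimers, whereas oxygen closure is irreversible. The only new stereocentre, the spiro carbon, should be set by the cis-fused lactone: oxygen adds to the planar radical on the exo face, syn to H-3a and H-9a and away from the carbocycle, which is also the face C5' occupied, so retention and radical closure converge on (R), while C5' becomes sp2 and its configuration in 15 is irrelevant. The step needs oxygen over carbon closure and ring closure over cycloreversion or hydrogen transfer; the thermodynamic sink (strain release, enol ether formation), free rotation of the formyl group into the geometry with oxygen syn to C4' before cleavage, high dilution and a radical inhibitor should secure this.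

**Compound list**

1 | methylglyoxal (2-oxopropanal) | CC(=O)C=O | starting material
2 | 2-(triphenylphosphoranylidene)propanal | CC(C=O)=P(c1ccccc1)(c1ccccc1)c1ccccc1 | starting material
3 | (2E)-2-methyl-4-oxopent-2-enal | CC(=O)/C=C(\C)C=O | intermediate
4 | methyl vinyl ketone (but-3-en-2-one) | CC(=O)C=C | starting material
5 | 2-(triisopropylsilyloxy)buta-1,3-diene | C=CC(=C)O[Si](C(C)C)(C(C)C)C(C)C | intermediate
6 | (1S,6S)-6-acetyl-1-methyl-4-[(triisopropylsilyl)oxy]cyclohex-3-ene-1-carbaldehyde (CHO and acetyl trans) | O=C[C@@]1(C)CC=C(O[Si](C(C)C)(C(C)C)C(C)C)C[C@@H]1C(C)=O | intermediate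
7 | {[(4R,5R)-4-ethenyl-4-methyl-5-(prop-1-en-2-yl)cyclohex-1-en-1-yl]oxy}tri(propan-2-yl)silane | C=C[C@@]1(C)CC=C(O[Si](C(C)C)(C(C)C)C(C)C)C[C@@H]1C(=C)C | intermediate
8 | (3R,4R)-4-ethenyl-4-methyl-3-(prop-1-en-2-yl)cyclohexan-1-one (ent-geijerone) | C=C[C@@]1(C)CCC(=O)C[C@@H]1C(=C)C | intermediate
9 | (1R,2R)-1-ethenyl-4-(1-methoxyethylidene)-1-methyl-2-(prop-1-en-2-yl)cyclohexane (E/Z mixture) | C=C[C@@]1(C)CCC(=C(C)OC)C[C@@H]1C(=C)C | intermediate
10 | 1-[(1S,3R,4R)-4-ethenyl-4-methyl-3-(prop-1-en-2-yl)cyclohexyl]ethan-1-one (acetyl, isopropenyl and methyl cis) | C=C[C@@]1(C)CC[C@H](C(C)=O)C[C@@H]1C(=C)C | intermediate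
11 | N'-{(1E)-1-[(1S,3R,4R)-4-ethenyl-4-methyl-3-(prop-1-en-2-yl)cyclohexyl]ethylidene}-2,4,6-tri(propan-2-yl)benzenesulfonohydrazide | C=C[C@@]1(C)CC[C@H](/C(C)=N/NS(=O)(=O)c2c(C(C)C)cc(C(C)C)cc2C(C)C)C[C@@H]1C(=C)C | intermediate
12 | {1-[(1S,3R,4R)-4-ethenyl-4-methyl-3-(prop-1-en-2-yl)cyclohexyl]ethenyl}lithium | C=C[C@@]1(C)CC[C@H](C(=C)[Li])C[C@@H]1C(=C)C | intermediate
13 | 2-[(1S,3R,4R)-4-ethenyl-4-methyl-3-(prop-1-en-2-yl)cyclohexyl]prop-2-enal (ent-elemenal) | C=C[C@@]1(C)CC[C@H](C(=C)C=O)C[C@@H]1C(=C)C | intermediate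
14 | (+)-alantolactone, (3aR,5S,8aR,9aR)-5,8a-dimethyl-3-methylidene-3a,5,6,7,8,8a,9,9a-octahydronaphtho[2,3-b]furan-2(3H)-one | C=C1C(=O)O[C@@H]2C[C@@]3(C)CCC[C@H](C)C3=C[C@H]12 | starting material
15 | (1S,2S,3a'R,5'S,8a'R,9a'R)-2-[(1S,3R,4R)-4-ethenyl-4-methyl-3-(prop-1-en-2-yl)cyclohexyl]-5',8a'-dimethyl-2'-oxo-3a',5',6',7',8',8a',9',9a'-octahydro-2'H-spiro[cyclobutane-1,3'-naphtho[2,3-b]furan]-2-carbaldehyde (cyclobutane C2 on the exo face of the lactone; formyl cis to the lactone carbon C3a') | C=C[C@@]1(C)CC[C@H]([C@@]5(C=O)CC[C@@]56C(=O)O[C@@H]7C[C@@]8(C)CCC[C@H](C)C8=C[C@H]67)C[C@@H]1C(=C)C | intermediate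
16 | (3R,3aS,5S,8aR,9aR)-5'-[(1S,3R,4R)-4-ethenyl-4-methyl-3-(prop-1-en-2-yl)cyclohexyl]-5,8a-dimethyl-3',3a,4',5,6,7,8,8a,9,9a-decahydro-2H-spiro[naphtho[2,3-b]furan-3,2'-pyran]-2-one (CNP0175206.1) | C=C[C@@]1(C)CC[C@H](C2=CO[C@@]3(CC2)C(=O)O[C@@H]2C[C@@]4(C)CCC[C@H](C)C4=C[C@@H]23)C[C@@H]1C(=C)C | target

**Step count.** Total: 9 steps. Longest linear sequence: 8 steps (steps 1, 3, 4, 5, 6, 7, 8, 9).

**Steps most likely to fail**

1. Step 9 (Proposed new method). The 1,4-diradical may undergo cycloreversion to 13 and 14, or hydrogen transfer from H-3a' (retro-ene opening), faster than C–O closure; closure may also be unselective at the spiro carbon. Fallback: the route sets out again from 13 and 14, by-passes 15 and arrives directly at 16 by a thermal hetero-Diels–Alder reaction of the s-cis enal (1-oxadiene) with the exocyclic alkene of 14 (concentrated toluene, 110–130 °C, hydroquinone, or 10–15 kbar at rt). This is known chemistry for 2-substituted acroleins and α-methylene lactones, and exo-face approach gives the same spiro configuration. No new compound is made (F0).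

2. Step 8. Triplet capture may be inefficient because the acyclic enal relaxes by twisting; homodimerisation of either partner, addition to the unactivated alkenes or oxetane formation at the formyl group may compete. Fallback: the route sets out from 13. Addition of 2-lithio-1-methylimidazole (THF, −78 °C) gives 2-[(1S,3R,4R)-4-ethenyl-4-methyl-3-(prop-1-en-2-yl)cyclohexyl]-1-(1-methyl-1H-imidazol-2-yl)prop-2-en-1-ol F1. MnO2 oxidation gives the α,β-unsaturated 2-acylimidazole F2. A visible-light photocatalytic radical-anion crossed [2+2] cycloaddition with 14 (Ru(bpy)3Cl2, LiBF4, i-Pr2NEt, MeCN), in which the β-carbon of the reduced enone adds to the CH2 of 14 (head-to-head), gives the spiro-cyclobutyl 2-acylimidazole F3. N-methylation (MeOTf) and NaBH4 (MeOH, 0 °C) cleave the acylimidazolium to the spiro-cyclobutylmethanol F4. Periodinane oxidation (DMP, CH2Cl2) comes back to the route at 15.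

3. Step 3. Ketone-directed instead of aldehyde-directed orientation, hetero-cycloaddition at a carbonyl group, or erosion of enantioselectivity by two-point binding of the keto-enal may occur. Fallback: the route sets out from 5 and commercial ethyl (2E)-3-formylbut-2-enoate, in which the aldehyde is the only group bound by the catalyst. The same catalysis gives ethyl (1S,2S)-2-formyl-2-methyl-5-[(triisopropylsilyl)oxy]cyclohex-4-ene-1-carboxylate F5. Wittig methylenation (Ph3P=CH2, THF) gives ethyl (1S,2R)-2-ethenyl-2-methyl-5-[(triisopropylsilyl)oxy]cyclohex-4-ene-1-carboxylate F6. MeLi/CeCl3 (THF, −78 °C) gives the tertiary alcohol 2-{(1S,6R)-6-ethenyl-6-methyl-3-[(triisopropylsilyl)oxy]cyclohex-3-en-1-yl}propan-2-ol F7. Dehydration toward the methyl group with methyl N-(triethylammoniosulfonyl)carbamate (benzene, 50 °C) comes back to the route at 7, which is desilylated to 8 as in step 4.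

**Further compounds**

F0 | step 9 | none | none
F1 | step 8 | 2-[(1S,3R,4R)-4-ethenyl-4-methyl-3-(prop-1-en-2-yl)cyclohexyl]-1-(1-methyl-1H-imidazol-2-yl)prop-2-en-1-ol (both carbinol epimers) | C=C[C@@]1(C)CC[C@H](C(=C)C(O)c2nccn2C)C[C@@H]1C(=C)C
F2 | step 8 | 2-[(1S,3R,4R)-4-ethenyl-4-methyl-3-(prop-1-en-2-yl)cyclohexyl]-1-(1-methyl-1H-imidazol-2-yl)prop-2-en-1-one | C=C[C@@]1(C)CC[C@H](C(=C)C(=O)c2nccn2C)C[C@@H]1C(=C)C
F3 | step 8 | spiro-cyclobutane of 15 with (1-methyl-1H-imidazol-2-yl)carbonyl in place of formyl | C=C[C@@]1(C)CC[C@H]([C@@]5(C(=O)c9nccn9C)CC[C@@]56C(=O)O[C@@H]7C[C@@]8(C)CCC[C@H](C)C8=C[C@H]67)C[C@@H]1C(=C)C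
F4 | step 8 | spiro-cyclobutane of 15 with hydroxymethyl in place of formyl | C=C[C@@]1(C)CC[C@H]([C@@]5(CO)CC[C@@]56C(=O)O[C@@H]7C[C@@]8(C)CCC[C@H](C)C8=C[C@H]67)C[C@@H]1C(=C)C
F5 | step 3 | ethyl (1S,2S)-2-formyl-2-methyl-5-[(triisopropylsilyl)oxy]cyclohex-4-ene-1-carboxylate | O=C[C@@]1(C)CC=C(O[Si](C(C)C)(C(C)C)C(C)C)C[C@@H]1C(=O)OCC
F6 | step 3 | ethyl (1S,2R)-2-ethenyl-2-methyl-5-[(triisopropylsilyl)oxy]cyclohex-4-ene-1-carboxylate | C=C[C@@]1(C)CC=C(O[Si](C(C)C)(C(C)C)C(C)C)C[C@@H]1C(=O)OCC
F7 | step 3 | 2-{(1S,6R)-6-ethenyl-6-methyl-3-[(triisopropylsilyl)oxy]cyclohex-3-en-1-yl}propan-2-ol | C=C[C@@]1(C)CC=C(O[Si](C(C)C)(C(C)C)C(C)C)C[C@@H]1C(C)(C)O
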